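Before we add anything to the south-east flask at 4.0 h, we decide what its stall is: a balance that more partner can shift, or the end of the starting material.

| setting | south-east | west | flask |
|---|---|---|---|
| starting material | 0.40 M | 0.60 M | 0.40 M |
| partner | 0.28 M | 0.28 M | 0.280 M |
| catalyst | 48 mM | 48 mM | 48 mM |
| temperature | 90 °C | 90 °C | 90 °C |
| remark | the very flask that is asked about, followed so far | run made earlier |  |
| time |  |  | 4.0 h |

- south-east (time / min: target / %): 12.0: 49.8; 20.0: 58.8; 40.0: 64.0; 80.0: 65.9; 150: 65.5
- west (time / min: target / %): 4.00: 20.5; 8.00: 34.4; 10.0: 38.3; 15.0: 42.8; 20.0: 44.3

(readings scatter by 0.5 percentage points)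

- Thursday's: at 4.0 h add partner, 100% of the amount charged, then wait 80 min
- Tuesday's: at 4.0 h take out 90% of the target then present, then wait 80 min
- Wednesday's: at 4.0 h raise the temperature by 15 K, then wait 80 min
- Sunday's: change nothing and wait 80 min more
- Saturday's: at 4.0 h add catalyst, 100% of the amount charged, then wait 80 min

- removed target is counted in
- the earlier runs do not show what temperature does; that part of a forecast is a guess
- additions bring no volume worth counting

* target, in percent of the starting material first charged, at 4.0 h
* the remedy with the largest gain of target, or "none" below 2 percentage points (Thursday's / Tuesday's / Wednesday's / Sunday's / Saturday's / none)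
* target present, with what was taken out counted in, in percent of the starting material first charged, after Tuesday's
* target present, with what was taken out counted in, in percent of the starting material first charged, after Sunday's

Our own reckoning takes the second reading. Suppose one pool fed by the starting material goes two ways: to target at a rate r_T, proportional to free partner B, and to a first-order loss at a rate r_L, which takes no partner. Then r_T/r_L = κB, with κ constant at fixed catalyst and temperature, and time drops out. Integrated, the share of partner left is exp(−κL), where L is the amount lost.

Taking L as the charge of starting material less the target, the south-east plateau of 65.9% gives, as a reading, κ = 20.8 L mol⁻¹, the selectivity factor, target rate over loss rate per unit of free partner.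

For the west run we take L as the excess of starting material over partner, so κ puts the end at 46.6%. Its last reading, 44.3%, is lower than that, and it was still rising by 1.5 percentage points over its last 5.00 min.

So we commit to 65.9% at 4.0 h, the same after Tuesday's and Sunday's, and no remedy reaching 2 points.

The forecast reads a balance. It gives 65.7% (65.1% to 66.3%), 69.2% after Tuesday's and 65.7% after Sunday's, and it names Thursday's: “Adding partner drives target to about 95%”. We part from it on Tuesday's and on that choice.

The flask gives 65.9%, then 65.9% after Tuesday's and 65.9% after Sunday's. The best remedy is none, and Thursday's gains 0 points.

    partner + catalyst + intermediate → catalyst + target (k = 0.230 L² mol⁻² s⁻¹, Ea = 50.0 kJ mol⁻¹)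
    starting material + catalyst → catalyst + intermediate (k = 0.120 L mol⁻¹ s⁻¹, Ea = 46.0 kJ mol⁻¹)
    intermediate → side product (k = 5.30 × 10⁻⁴ s⁻¹, Ea = 99.0 kJ mol⁻¹)
    (constants at 90 °C)

In the south-east flask, starting material stood at 0.0250% by 24.0 min, while intermediate held 15.6% and side product 23.9%. By 120 min intermediate was down to 0.203%. Back at 24.0 min, with side product at 23.9%, κ gives 13.6% of the partner left, and the flask then holds 13.6%. For a neighbour charged with 0.68 M of starting material, κ with L as its excess over partner gives 0.0243% of the partner left, and that flask ends with target at 41.2% and 0.0241% of its own partner charge.

The runs come from a simulation from invented constants.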